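**Retrosynthetic overview**

1. Locants: ring B (cycloheptenone) = C1(CH3)=C2–C3(=O)–C4(CH3)–C5(H)–C6(OAr)–C7H2; ring A (cyclopentane) = C4–C8–C9–C10(OH)(iPr)–C5.
2. Target ⇒ hydroxy enone 16 + acid 17 (ester C6–O bond; two silyl ethers removed last).
3. Ring B is closed last, across C6–C7. The array C3(=O)–C2=C1(CH3)–C7–C6(OH) is the retron of a carbonyl-ene reaction followed by conjugation, so 16 ⇒ ring A aldehyde 14 with the CHO (C6) on C5 and a deconjugated 3-methylbut-3-enoyl arm (C3, C2, C1, C7) on C4. The trans placement of these two arms on ring A shuts off the five-membered aldol alternative.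
4. 14 ⇒ cyclopentanone 6: C10 carbinol by isopropyl addition; acyl arm grown from a 1-silylvinyl group (epoxysilane, oxirane, CH2=C(CH3)MgBr/CuI, oxidation); C6 stored as a dimethyl acetal.
5. 6 ⇒ 3-methylcyclopent-2-enone 1: enantioselective conjugate addition of a silylvinylalane sets C4, and the trapped enolate is formylated (as acetal) at C5. Ring A is present from the start; ring B is the only ring closed (step 9).

Key step: step 9

Remark on the chemistry: 8, 9 and 10 are carried as mixtures of epimers at the carbon that becomes the C3 ketone in step 7; acid 17 and the chiral imidazolinium sulfonate (NHC precursor) are taken as purchasable.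

**Route**

Step 1
Reactants: 1 3-methylcyclopent-2-en-1-one; 2 ethynyl(trimethyl)silane
Product: 5 (S)-triethyl({3-methyl-3-[1-(trimethylsilyl)ethenyl]cyclopent-1-en-1-yl}oxy)silane, via vinylalane 3 (not isolated), via aluminium enolate 4 (not isolated)
Conditions: 2, iBu2AlH, hexanes, 55 °C; then 1, Cu(OTf)2 (5 mol %), chiral sulfonate-bearing N-aryl imidazolinium salt (NHC precursor, 5 mol %, enantiomer chosen for the (S) centre), THF, 4 °C; then Et3SiOTf, −78 → 0 °C
Reagents that add atoms: triethylsilyl trifluoromethanesulfonate, CC[Si](CC)(CC)OS(=O)(=O)C(F)(F)F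
Why: Hydroalumination gives the α-silylvinylalane, whose copper–NHC-catalysed enantioselective conjugate addition to the β-methyl enone (a known reaction class for this type of enone and alane) sets the quaternary C4 centre under catalyst control, and O-silylation of the aluminium enolate fixes the enolate regiochemistry toward C5.

Step 2
Reactants: 5 (S)-triethyl({3-methyl-3-[1-(trimethylsilyl)ethenyl]cyclopent-1-en-1-yl}oxy)silane
Product: 6 (2S,3S)-2-(dimethoxymethyl)-3-methyl-3-[1-(trimethylsilyl)ethenyl]cyclopentan-1-one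
Conditions: HC(OMe)3, Me3SiOTf (10 mol %), CH2Cl2, −78 °C
Reagents that add atoms: trimethyl orthoformate, COC(OC)OC
Why: Mukaiyama-type reaction of the silyl enol ether with the dimethoxycarbenium ion from the orthoester puts the masked formyl carbon (C6) on C5 anti to the bulky 1-silylvinyl group of the neighbouring quaternary carbon (cis to the C4 methyl), and this trans isomer is also the one favoured if C5 equilibrates.

Step 3
Reactants: 6 (2S,3S)-2-(dimethoxymethyl)-3-methyl-3-[1-(trimethylsilyl)ethenyl]cyclopentan-1-one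
Product: 7 (1R,2R,3S)-2-(dimethoxymethyl)-3-methyl-1-(propan-2-yl)-3-[1-(trimethylsilyl)ethenyl]cyclopentan-1-ol
Conditions: iPrMgCl, CeCl3 (anhydrous), THF, −78 → 0 °C
Reagents that add atoms: isopropylmagnesium chloride, CC(C)[Mg]Cl
Why: Organocerium 1,2-addition (chosen to suppress enolisation and β-hydride reduction) should take place on the ketone face opposite the adjacent acetal arm and the pseudoaxial C4 methyl group, which sets C10 with the hydroxyl cis to C6.

Step 4
Reactants: 7 (1R,2R,3S)-2-(dimethoxymethyl)-3-methyl-1-(propan-2-yl)-3-[1-(trimethylsilyl)ethenyl]cyclopentan-1-ol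
Product: 8 (1R,2R,3S)-2-(dimethoxymethyl)-3-methyl-1-(propan-2-yl)-3-[2-(trimethylsilyl)oxiran-2-yl]cyclopentan-1-ol (both epimers at the oxirane carbon)
Conditions: mCPBA, NaHCO3, CH2Cl2, 0 °C
Reagents that add atoms: 3-chloroperoxybenzoic acid, OOC(=O)c1cccc(Cl)c1
Why: Prilezhaev epoxidation of the only alkene, the electron-rich vinylsilane, under buffered conditions; the oxirane carbon is formed as an inconsequential mixture because it becomes the ketone carbon in step 7.

Step 5
Reactants: 8 (1R,2R,3S)-2-(dimethoxymethyl)-3-methyl-1-(propan-2-yl)-3-[2-(trimethylsilyl)oxiran-2-yl]cyclopentan-1-ol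
Product: 9 (1R,2R,3S)-2-(dimethoxymethyl)-3-methyl-3-(oxiran-2-yl)-1-(propan-2-yl)cyclopentan-1-ol (both epimers at the oxirane carbon)
Conditions: Bu4NF, wet DMSO, 60 °C
Reagents that add atoms: none
Why: Fluoride-induced protodesilylation of the α,β-epoxysilane (attack at silicon, protonation of the oxiranyl anion) is a known way to unveil the parent oxirane and should leave acetal and tertiary alcohol untouched.

Step 6
Reactants: 9 (1R,2R,3S)-2-(dimethoxymethyl)-3-methyl-3-(oxiran-2-yl)-1-(propan-2-yl)cyclopentan-1-ol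
Product: 10 (1R,2R,3S)-2-(dimethoxymethyl)-3-(1-hydroxy-3-methylbut-3-en-1-yl)-3-methyl-1-(propan-2-yl)cyclopentan-1-ol (both carbinol epimers)
Conditions: CH2=C(CH3)MgBr (3 equiv), CuI (10 mol %), THF, −30 → 0 °C
Reagents that add atoms: isopropenylmagnesium bromide, CC(=C)[Mg]Br
Why: Copper-catalysed SN2 opening of the monosubstituted epoxide by the alkenyl Grignard reagent at the unhindered CH2 terminus (C2) attaches C1, its methyl group and C7 in one operation.

Step 7
Reactants: 10 (1R,2R,3S)-2-(dimethoxymethyl)-3-(1-hydroxy-3-methylbut-3-en-1-yl)-3-methyl-1-(propan-2-yl)cyclopentan-1-ol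
Product: 11 1-[(1S,2R,3R)-2-(dimethoxymethyl)-3-hydroxy-1-methyl-3-(propan-2-yl)cyclopentyl]-3-methylbut-3-en-1-one
Conditions: Dess–Martin periodinane, NaHCO3, CH2Cl2, 0 °C → rt
Reagents that add atoms: none
Why: Dess–Martin oxidation of the secondary carbinol (the tertiary alcohol is inert) under bicarbonate buffering should give the β,γ-unsaturated ketone without moving the double bond into conjugation.

Step 8
Reactants: 11 1-[(1S,2R,3R)-2-(dimethoxymethyl)-3-hydroxy-1-methyl-3-(propan-2-yl)cyclopentyl]-3-methylbut-3-en-1-one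
Product: 14 (1R,2S,5R)-2-methyl-2-(3-methylbut-3-enoyl)-5-(propan-2-yl)-5-[(triethylsilyl)oxy]cyclopentane-1-carbaldehyde, via silyl ether 12 (not isolated), via pyridinium salt 13 (not isolated)
Conditions: Et3SiOTf (3 equiv), 2,6-lutidine (4 equiv), CH2Cl2, −78 → 0 °C; then H2O, rt
Reagents that add atoms: triethylsilyl trifluoromethanesulfonate, CC[Si](CC)(CC)OS(=O)(=O)C(F)(F)F; water, O
Why: The silyl triflate/2,6-lutidine pair first silylates the tertiary alcohol and then ionises the dimethyl acetal to a pyridinium N,O-acetal that water hydrolyses to the aldehyde (a known near-neutral, chemoselective acetal cleavage), conditions under which the silyl ether and the hindered, deconjugated ketone should persist.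

Step 9
Reactants: 14 (1R,2S,5R)-2-methyl-2-(3-methylbut-3-enoyl)-5-(propan-2-yl)-5-[(triethylsilyl)oxy]cyclopentane-1-carbaldehyde
Product: 16 (3R,3aS,4S,8aS)-4-hydroxy-6,8a-dimethyl-3-(propan-2-yl)-3-[(triethylsilyl)oxy]-2,3,3a,4,5,8a-hexahydroazulen-8(1H)-one, via methylidene alcohol 15 (not isolated)
Conditions: Me2AlCl (2 equiv), CH2Cl2, −78 → −20 °C; aq. NaHCO3; then DBU (20 mol %), CH2Cl2, rt
Reagents that add atoms: none
Why: Me2AlCl binds the C6 aldehyde, the terminal carbon (C7) of the 1,1-disubstituted alkene attacks it while an allylic hydrogen passes to oxygen (type 2 intramolecular carbonyl-ene reaction, concerted to stepwise), and the aluminium alkoxide then loses methane so that the closure is irreversible. The closest known reaction type is the alkylaluminium halide-promoted type 2 ene cyclisation of 6-methylhept-6-enals to 3-methylidenecycloheptanols. Ring B closes by a 7-exo-trig attack on the carbonyl in which both alkene carbons (C1 and C7) end up inside the new ring. The new C6 stereocentre is substrate-controlled: in the chair-like transition state the aluminium-bound oxygen sits pseudo-equatorial and C7 approaches anti to the bulky C10 centre, the Et3Si ether preventing chelation, which should place the oxygen anti to C4 with H5 and H6 anti. The step needs C–C bond formation at C7 and not aldol attack through C2, and needs the alkene to stay deconjugated until it has reacted: the trans arrangement of the two arms on ring A would force a trans-fused bicyclo[3.3.0]octane in the aldol mode, and the proton-scavenging Lewis acid at low temperature should not isomerise the β,γ-enone. DBU finally moves the exocyclic double bond (or any chloride-trapped form of it) into conjugation with the C3 ketone, the thermodynamic sink.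

Step 10
Reactants: 16 (3R,3aS,4S,8aS)-4-hydroxy-6,8a-dimethyl-3-(propan-2-yl)-3-[(triethylsilyl)oxy]-2,3,3a,4,5,8a-hexahydroazulen-8(1H)-one; 17 4-[(tert-butyldimethylsilyl)oxy]benzoic acid
Product: 18 (3R,3aS,4S,8aS)-6,8a-dimethyl-8-oxo-3-(propan-2-yl)-3-[(triethylsilyl)oxy]-1,2,3,3a,4,5,8,8a-octahydroazulen-4-yl 4-[(tert-butyldimethylsilyl)oxy]benzoate
Conditions: DCC, DMAP, CH2Cl2, 0 °C → rt
Reagents that add atoms: none
Why: Steglich esterification (carbodiimide activation, DMAP acyl transfer) acylates the only free hydroxyl with retention at C6, the tertiary C10 oxygen being blocked.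

Step 11
Reactants: 18 (3R,3aS,4S,8aS)-6,8a-dimethyl-8-oxo-3-(propan-2-yl)-3-[(triethylsilyl)oxy]-1,2,3,3a,4,5,8,8a-octahydroazulen-4-yl 4-[(tert-butyldimethylsilyl)oxy]benzoate
Product: 19 (3R,3aS,4S,8aS)-3-hydroxy-6,8a-dimethyl-8-oxo-3-(propan-2-yl)-1,2,3,3a,4,5,8,8a-octahydroazulen-4-yl 4-hydroxybenzoate
Conditions: HF·pyridine, pyridine, THF, 0 °C → rt
Reagents that add atoms: none
Why: Fluoride-driven desilylation under buffered, non-basic conditions should remove the aryl and the tertiary silyl ether together while avoiding base-induced vinylogous β-elimination of the δ-acyloxy enone or ester cleavage.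

**Compound list**

1 | 3-methylcyclopent-2-en-1-one | CC1=CC(=O)CC1 | starting material
2 | ethynyl(trimethyl)silane | C#C[Si](C)(C)C | starting material
3 | bis(2-methylpropyl)[1-(trimethylsilyl)ethenyl]alumane | C=C([Si](C)(C)C)[Al](CC(C)C)CC(C)C | intermediate (not isolated)
4 | bis(2-methylpropyl)({(3S)-3-methyl-3-[1-(trimethylsilyl)ethenyl]cyclopent-1-en-1-yl}oxy)alumane | C=C([Si](C)(C)C)[C@@]1(C)CCC(O[Al](CC(C)C)CC(C)C)=C1 | intermediate (not isolated)
5 | (S)-triethyl({3-methyl-3-[1-(trimethylsilyl)ethenyl]cyclopent-1-en-1-yl}oxy)silane | C=C([Si](C)(C)C)[C@@]1(C)CCC(O[Si](CC)(CC)CC)=C1 | intermediate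
6 | (2S,3S)-2-(dimethoxymethyl)-3-methyl-3-[1-(trimethylsilyl)ethenyl]cyclopentan-1-one | C=C([Si](C)(C)C)[C@@]1(C)CCC(=O)[C@@H]1C(OC)OC | intermediate
7 | (1R,2R,3S)-2-(dimethoxymethyl)-3-methyl-1-(propan-2-yl)-3-[1-(trimethylsilyl)ethenyl]cyclopentan-1-ol | C=C([Si](C)(C)C)[C@@]1(C)CC[C@@](O)(C(C)C)[C@@H]1C(OC)OC | intermediate
8 | (1R,2R,3S)-2-(dimethoxymethyl)-3-methyl-1-(propan-2-yl)-3-[2-(trimethylsilyl)oxiran-2-yl]cyclopentan-1-ol, epimers at the oxirane carbon | C[Si](C)(C)C1(CO1)[C@@]2(C)CC[C@@](O)(C(C)C)[C@@H]2C(OC)OC | intermediate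
9 | (1R,2R,3S)-2-(dimethoxymethyl)-3-methyl-3-(oxiran-2-yl)-1-(propan-2-yl)cyclopentan-1-ol, epimers at the oxirane carbon | C1OC1[C@@]2(C)CC[C@@](O)(C(C)C)[C@@H]2C(OC)OC | intermediate
10 | (1R,2R,3S)-2-(dimethoxymethyl)-3-(1-hydroxy-3-methylbut-3-en-1-yl)-3-methyl-1-(propan-2-yl)cyclopentan-1-ol, carbinol epimers | CC(=C)CC(O)[C@@]1(C)CC[C@@](O)(C(C)C)[C@@H]1C(OC)OC | intermediate
11 | 1-[(1S,2R,3R)-2-(dimethoxymethyl)-3-hydroxy-1-methyl-3-(propan-2-yl)cyclopentyl]-3-methylbut-3-en-1-one | CC(=C)CC(=O)[C@@]1(C)CC[C@@](O)(C(C)C)[C@@H]1C(OC)OC | intermediate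
12 | 1-[(1S,2R,3R)-2-(dimethoxymethyl)-1-methyl-3-(propan-2-yl)-3-[(triethylsilyl)oxy]cyclopentyl]-3-methylbut-3-en-1-one | CC(=C)CC(=O)[C@@]1(C)CC[C@@](O[Si](CC)(CC)CC)(C(C)C)[C@@H]1C(OC)OC | intermediate (not isolated)
13 | 1-[methoxy{(1R,2S,5R)-2-methyl-2-(3-methylbut-3-enoyl)-5-(propan-2-yl)-5-[(triethylsilyl)oxy]cyclopentyl}methyl]-2,6-dimethylpyridin-1-ium trifluoromethanesulfonate, either configuration at the N,O-acetal carbon | CC(=C)CC(=O)[C@@]1(C)CC[C@@](O[Si](CC)(CC)CC)(C(C)C)[C@@H]1C(OC)[n+]1c(C)cccc1C.[O-]S(=O)(=O)C(F)(F)F | intermediate (not isolated)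
14 | (1R,2S,5R)-2-methyl-2-(3-methylbut-3-enoyl)-5-(propan-2-yl)-5-[(triethylsilyl)oxy]cyclopentane-1-carbaldehyde | CC(=C)CC(=O)[C@@]1(C)CC[C@@](O[Si](CC)(CC)CC)(C(C)C)[C@@H]1C=O | intermediate
15 | (3R,3aS,4S,8aS)-4-hydroxy-8a-methyl-6-methylidene-3-(propan-2-yl)-3-[(triethylsilyl)oxy]octahydroazulen-8(1H)-one | C=C1CC(=O)[C@@]2(C)CC[C@@](O[Si](CC)(CC)CC)(C(C)C)[C@@H]2[C@@H](O)C1 | intermediate (not isolated)
16 | (3R,3aS,4S,8aS)-4-hydroxy-6,8a-dimethyl-3-(propan-2-yl)-3-[(triethylsilyl)oxy]-2,3,3a,4,5,8a-hexahydroazulen-8(1H)-one | CC1=CC(=O)[C@@]2(C)CC[C@@](O[Si](CC)(CC)CC)(C(C)C)[C@@H]2[C@@H](O)C1 | intermediate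
17 | 4-[(tert-butyldimethylsilyl)oxy]benzoic acid | CC(C)(C)[Si](C)(C)Oc1ccc(cc1)C(O)=O | starting material
18 | (3R,3aS,4S,8aS)-6,8a-dimethyl-8-oxo-3-(propan-2-yl)-3-[(triethylsilyl)oxy]-1,2,3,3a,4,5,8,8a-octahydroazulen-4-yl 4-[(tert-butyldimethylsilyl)oxy]benzoate | CC1=CC(=O)[C@@]2(C)CC[C@@](O[Si](CC)(CC)CC)(C(C)C)[C@@H]2[C@@H](OC(=O)c2ccc(O[Si](C)(C)C(C)(C)C)cc2)C1 | intermediate
19 | (3R,3aS,4S,8aS)-3-hydroxy-6,8a-dimethyl-8-oxo-3-(propan-2-yl)-1,2,3,3a,4,5,8,8a-octahydroazulen-4-yl 4-hydroxybenzoate | CC1=CC(=O)[C@@]2(C)CC[C@@](O)(C(C)C)[C@@H]2[C@@H](OC(=O)c2ccc(O)cc2)C1 | target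

**Step count and risks**

Total step count: 11. Longest linear sequence: 11 steps (1 → 19); 2 and 17 enter as purchased fragments.

Steps most likely to fail:

Step 9 (ring closure). The alkene may drift into conjugation with the C3 ketone before it has attacked the aldehyde, or the two faces of the aldehyde may be poorly differentiated. The fallback replaces the ene donor by an allylsilane and sets out from oxirane 9. Copper-catalysed opening with CH2=C(MgBr)CH2SiMe3 (from commercial (2-bromoallyl)trimethylsilane and Mg, CuI cat.) would give the allylsilane diol F1. Dess–Martin oxidation would give the allylsilane ketone F2, and Et3SiOTf/2,6-lutidine followed by water the allylsilane aldehyde F3. BF3·OEt2 at −78 °C would then close ring B by an intramolecular Hosomi–Sakurai allylation, which is irreversible, regiodefined by silicon and run at a temperature where the alkene cannot isomerise. The fallback returns to the route at 15 and, after the DBU treatment of step 9, at 16.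

Step 5 (protodesilylation). Cleavage of the C–Si bond at the fully substituted oxirane carbon may be slow enough for opening of the epoxide under the basic fluoride conditions to compete. The fallback changes the order of events and sets out from epoxysilane 8. Copper-catalysed opening with CH2=C(CH3)MgBr at the CH2 terminus would give the α-hydroxysilane F4. A base-induced Brook rearrangement with protonation (KOtBu cat., wet DMSO) would then remove silicon after the carbon chain is in place, returning at diol 10.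

Step 3 (isopropyl addition). With the branched Grignard reagent, enolisation or β-hydride reduction of the hindered ketone may outrun addition. The fallback uses an sp2 nucleophile without β-hydrogens and then saturates it, setting out from ketone 6. CH2=C(CH3)MgBr/CeCl3 would give the isopropenyl carbinol F5. Hydroxyl-directed hydrogenation with [Rh(nbd)(dppb)]BF4 and H2 should then reduce only the alkene next to the tertiary alcohol, since the vinylsilane is remote from the directing group and more hindered, returning at 7.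

**Further compounds**

F1 | step 9 | (1R,2R,3S)-2-(dimethoxymethyl)-3-{1-hydroxy-3-[(trimethylsilyl)methyl]but-3-en-1-yl}-3-methyl-1-(propan-2-yl)cyclopentan-1-ol, carbinol epimers | C[Si](C)(C)CC(=C)CC(O)[C@@]1(C)CC[C@@](O)(C(C)C)[C@@H]1C(OC)OC
F2 | step 9 | 1-[(1S,2R,3R)-2-(dimethoxymethyl)-3-hydroxy-1-methyl-3-(propan-2-yl)cyclopentyl]-3-[(trimethylsilyl)methyl]but-3-en-1-one | C[Si](C)(C)CC(=C)CC(=O)[C@@]1(C)CC[C@@](O)(C(C)C)[C@@H]1C(OC)OC
F3 | step 9 | (1R,2S,5R)-2-methyl-5-(propan-2-yl)-5-[(triethylsilyl)oxy]-2-{3-[(trimethylsilyl)methyl]but-3-enoyl}cyclopentane-1-carbaldehyde | C[Si](C)(C)CC(=C)CC(=O)[C@@]1(C)CC[C@@](O[Si](CC)(CC)CC)(C(C)C)[C@@H]1C=O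
F4 | step 5 | (1R,2R,3S)-2-(dimethoxymethyl)-3-[1-hydroxy-3-methyl-1-(trimethylsilyl)but-3-en-1-yl]-3-methyl-1-(propan-2-yl)cyclopentan-1-ol, epimers at the silyl carbinol | CC(=C)CC(O)([Si](C)(C)C)[C@@]1(C)CC[C@@](O)(C(C)C)[C@@H]1C(OC)OC
F5 | step 3 | (1S,2R,3S)-2-(dimethoxymethyl)-3-methyl-1-(prop-1-en-2-yl)-3-[1-(trimethylsilyl)ethenyl]cyclopentan-1-ol | C=C([Si](C)(C)C)[C@@]1(C)CC[C@@](O)(C(C)=C)[C@@H]1C(OC)OC
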